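The oxane is cut at O1–C2 and C5–C6 (numbering: C2 bears the bromopentenyl chain, C3 Br, C5 Cl, C6 the enynyl chain). O1–C6 is then an aldehyde carbonyl, C5 a nitronate carbon and C2 the β-carbon of an enoate. One base-mediated domino nitroaldol/oxa-Michael reaction of an aldehyde with an ε-nitro-γ-silyloxy enoate should form both bonds and close the ring with every substituent equatorial, steered by the single C3 stereocenter. The step exploits the vicinal O1–C6/C5-heteroatom pair and the CH2 group on C2. The nitro group then becomes the axial chloride (Nef, reduction, inversion) and the silyl ether the axial bromide.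

Key step: step 5

Remark: the oxane atoms keep the numbering O1, C2 (bromopentenyl arm), C3, C4, C5, C6 (enynyl arm) in every intermediate; compounds 1, 3, 8, 15 and 21 are taken as purchasable.

Step 1
Reactants: 1 methyl 4-nitrobutanoate
Product: 2 4-nitrobutanal
Conditions: DIBAL-H (i-Bu2AlH), CH2Cl2, −78 °C
Reagents that add atoms: none
Why: Partial ester reduction: the tetrahedral aluminium hemiacetal formed by i-Bu2AlH is stable at −78 °C and collapses to the aldehyde only on work-up, and the aliphatic nitro group is not reduced under these conditions.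

Step 2
Reactants: 2 4-nitrobutanal; 3 ethyl (triphenylphosphoranylidene)acetate
Product: 5 ethyl (2E,4S)-6-nitro-4-[(phenylamino)oxy]hex-2-enoate, via aminoxy aldehyde 4 (not isolated)
Conditions: PhNO, D-proline (20 mol %), DMSO, rt; then 3, 0 °C to rt
Reagents that add atoms: nitrosobenzene, O=Nc1ccccc1
Why: Proline α-aminoxylation (enamine catalysis): the enamine of 2 with D-proline attacks the nitroso oxygen on one face under direction by the carboxylic acid, which should set the (S) center, and the labile aldehyde 4 is trapped at once by a Wittig reaction with stabilised ylide 3, which should give the (E)-enoate.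

Step 3
Reactants: 5 ethyl (2E,4S)-6-nitro-4-[(phenylamino)oxy]hex-2-enoate
Product: 6 ethyl (2E,4S)-4-hydroxy-6-nitrohex-2-enoate
Conditions: Cu(OAc)2 (30 mol %), EtOH, rt
Reagents that add atoms: none
Why: Cu(OAc)2-catalysed N–O bond cleavage of the O-alkyl N-phenylhydroxylamine should release the allylic alcohol under neutral conditions that leave the nitro group, the enoate and the stereocenter untouched.

Step 4
Reactants: 6 ethyl (2E,4S)-4-hydroxy-6-nitrohex-2-enoate
Product: 7 ethyl (2E,4S)-4-(tert-butyldimethylsilyloxy)-6-nitrohex-2-enoate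
Conditions: TBSCl, imidazole, DMF, rt
Reagents that add atoms: tert-butyldimethylsilyl chloride, CC(C)(C)[Si](C)(C)Cl
Why: Silylation of the secondary alcohol with TBSCl and imidazole gives a base-stable ether that protects the future C3 oxygen and acts as the equatorial control element in the domino step.

Step 5
Reactants: 7 ethyl (2E,4S)-4-(tert-butyldimethylsilyloxy)-6-nitrohex-2-enoate; 8 3-(4-methoxybenzyloxy)propanal
Product: 10 ethyl 2-[(2R,3S,5R,6S)-3-(tert-butyldimethylsilyloxy)-6-[2-(4-methoxybenzyloxy)ethyl]-5-nitrooxan-2-yl]acetate, via nitroaldol 9 (not isolated)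
Conditions: 8 (2 equiv), DBU (1 equiv), MeCN, 0 °C to 40 °C
Reagents that add atoms: none
Why: DBU turns the nitro group of 7 into a nitronate that adds reversibly to aldehyde 8 (Henry reaction, C5–C6), and the hydroxyl of nitroaldol 9 then adds to the (E)-enoate (intramolecular oxa-Michael addition, O1–C2). The closest known reaction type is the domino nitroaldol/hetero-Michael cyclisation that gives nitro-substituted tetrahydropyrans and nitro sugars. The oxane closes in the 6-exo-trig mode through a chair in which the C3 silyloxy group and the new CH2CO2Et arm are both equatorial, so C2 is set by C3 (2,3-trans). C6 and C5 are set by thermodynamics: retro-nitroaldol cleavage, nitronate reprotonation and reversible oxa-Michael addition should funnel the isomers of 9 into the all-equatorial oxane (2,6-cis, 5,6-trans), C5 is erased in step 6 and C6 can still settle next to the ketone there. The step needs the nitronate to attack the aldehyde and not the β-substituted enoate, which the higher electrophilicity and the excess of 8 secure, and a benzylic ether in 8 instead of a silyl ether slows β-elimination to acrolein.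

Step 6
Reactants: 10 ethyl 2-[(2R,3S,5R,6S)-3-(tert-butyldimethylsilyloxy)-6-[2-(4-methoxybenzyloxy)ethyl]-5-nitrooxan-2-yl]acetate
Product: 11 ethyl 2-[(2R,3S,6S)-3-(tert-butyldimethylsilyloxy)-6-[2-(4-methoxybenzyloxy)ethyl]-5-oxooxan-2-yl]acetate
Conditions: t-BuOK, THF, 0 °C; then KMnO4, MgSO4, H2O, 0 °C
Reagents that add atoms: potassium permanganate, [K+].[O-][Mn](=O)(=O)=O
Why: Nef reaction: the potassium nitronate of 10 is oxidised at carbon by KMnO4, which should give the C5 ketone and nitrite, and C6 next to the new ketone can settle in the equatorial (2,6-cis) form.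

Step 7
Reactants: 11 ethyl 2-[(2R,3S,6S)-3-(tert-butyldimethylsilyloxy)-6-[2-(4-methoxybenzyloxy)ethyl]-5-oxooxan-2-yl]acetate
Product: 12 ethyl 2-[(2R,3S,5R,6S)-3-(tert-butyldimethylsilyloxy)-5-hydroxy-6-[2-(4-methoxybenzyloxy)ethyl]oxan-2-yl]acetate
Conditions: NaBH4, MeOH, −40 °C
Reagents that add atoms: none
Why: Hydride reduction of the ring ketone: the small reagent NaBH4 should attack C5 along the axial trajectory of the chair that carries all substituents equatorial, which gives the equatorial alcohol trans to the C6 arm, and the ester is not reduced at this temperature.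

Step 8
Reactants: 12 ethyl 2-[(2R,3S,5R,6S)-3-(tert-butyldimethylsilyloxy)-5-hydroxy-6-[2-(4-methoxybenzyloxy)ethyl]oxan-2-yl]acetate
Product: 13 ethyl 2-[(2R,3S,5S,6S)-3-(tert-butyldimethylsilyloxy)-5-chloro-6-[2-(4-methoxybenzyloxy)ethyl]oxan-2-yl]acetate
Conditions: CCl4, P(n-Oct)3, toluene, 70 °C
Reagents that add atoms: tetrachloromethane, ClC(Cl)(Cl)Cl
Why: Appel chlorination: the alkoxyphosphonium salt of the equatorial C5 alcohol is displaced by chloride in an SN2 reaction with inversion, which should put chlorine axial and cis to the C6 arm.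

Step 9
Reactants: 13 ethyl 2-[(2R,3S,5S,6S)-3-(tert-butyldimethylsilyloxy)-5-chloro-6-[2-(4-methoxybenzyloxy)ethyl]oxan-2-yl]acetate
Product: 14 2-[(2R,3S,5S,6S)-3-(tert-butyldimethylsilyloxy)-5-chloro-6-[2-(4-methoxybenzyloxy)ethyl]oxan-2-yl]acetaldehyde
Conditions: DIBAL-H (i-Bu2AlH), CH2Cl2, −78 °C
Reagents that add atoms: none
Why: Partial reduction of the ethyl ester at −78 °C should stop at the aldehyde through a stable tetrahedral intermediate, and the secondary chloride and both ethers are inert.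

Step 10
Reactants: 15 bis(pinacolatoboryl)methane
Product: 16 1,1-bis(pinacolatoboryl)propane
Conditions: LiTMP, THF, 0 °C; then EtI, 0 °C to rt
Reagents that add atoms: iodoethane, CCI
Why: The α-boryl-stabilised carbanion made from 15 with LiTMP is alkylated by iodoethane (alkylation of a geminal diboryl carbanion).

Step 11
Reactants: 14 2-[(2R,3S,5S,6S)-3-(tert-butyldimethylsilyloxy)-5-chloro-6-[2-(4-methoxybenzyloxy)ethyl]oxan-2-yl]acetaldehyde; 16 1,1-bis(pinacolatoboryl)propane
Product: 17 (2R,3S,5S,6S)-3-(tert-butyldimethylsilyloxy)-5-chloro-6-[2-(4-methoxybenzyloxy)ethyl]-2-[(2Z)-3-(pinacolatoboryl)pent-2-en-1-yl]oxane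
Conditions: 16, LiTMP, THF, 0 °C; then 14, −78 °C to rt
Reagents that add atoms: none
Why: Boron–Wittig olefination: the lithiated geminal bis(boronate) adds to aldehyde 14 and the alkoxide removes one boryl group in a syn B–O elimination through the rotamer that keeps the aldehyde-derived CH2 group anti to the remaining boryl group, so ethyl and the ring CH2 should end up cis in the (Z)-alkenyl boronate.

Step 12
Reactants: 17 (2R,3S,5S,6S)-3-(tert-butyldimethylsilyloxy)-5-chloro-6-[2-(4-methoxybenzyloxy)ethyl]-2-[(2Z)-3-(pinacolatoboryl)pent-2-en-1-yl]oxane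
Product: 18 (2R,3S,5S,6S)-2-[(2E)-3-bromopent-2-en-1-yl]-3-(tert-butyldimethylsilyloxy)-5-chloro-6-[2-(4-methoxybenzyloxy)ethyl]oxane
Conditions: CuBr2, MeOH/H2O, 50 °C
Reagents that add atoms: copper dibromide, [Cu+2].[Br-].[Br-]
Why: Copper-mediated bromodeboronation with CuBr2 replaces boron by bromine at the same alkene position with retention of geometry, so bromine should be trans to the ring CH2 (the descriptor becomes E only because Br outranks carbon).

Step 13
Reactants: 18 (2R,3S,5S,6S)-2-[(2E)-3-bromopent-2-en-1-yl]-3-(tert-butyldimethylsilyloxy)-5-chloro-6-[2-(4-methoxybenzyloxy)ethyl]oxane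
Product: 19 (2R,3S,5S,6S)-2-[(2E)-3-bromopent-2-en-1-yl]-3-(tert-butyldimethylsilyloxy)-5-chloro-6-(2-hydroxyethyl)oxane
Conditions: DDQ, CH2Cl2, pH 7 buffer, 0 °C to rt
Reagents that add atoms: none
Why: Oxidative cleavage of the 4-methoxybenzyl ether by DDQ (hydride abstraction at the electron-rich benzylic position, then hydrolysis) should free the primary alcohol and spare the silyl ether, both halides and the alkene.

Step 14
Reactants: 19 (2R,3S,5S,6S)-2-[(2E)-3-bromopent-2-en-1-yl]-3-(tert-butyldimethylsilyloxy)-5-chloro-6-(2-hydroxyethyl)oxane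
Product: 20 (2R,3S,5S,6S)-2-[(2E)-3-bromopent-2-en-1-yl]-3-(tert-butyldimethylsilyloxy)-5-chloro-6-(2-oxoethyl)oxane
Conditions: DMP (triacetoxy periodinane), NaHCO3, CH2Cl2, rt
Reagents that add atoms: none
Why: Oxidation of the primary alcohol with the periodinane under buffered neutral conditions should stop at the aldehyde and avoid β-elimination of the ring oxygen.

Step 15
Reactants: 20 (2R,3S,5S,6S)-2-[(2E)-3-bromopent-2-en-1-yl]-3-(tert-butyldimethylsilyloxy)-5-chloro-6-(2-oxoethyl)oxane; 21 1,3-bis(triisopropylsilyl)propyne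
Product: 22 (2R,3S,5S,6S)-2-[(2E)-3-bromopent-2-en-1-yl]-3-(tert-butyldimethylsilyloxy)-5-chloro-6-[(2Z)-5-(triisopropylsilyl)pent-2-en-4-yn-1-yl]oxane
Conditions: 21, n-BuLi, THF, −20 °C; then 20, −78 °C to rt
Reagents that add atoms: none
Why: Peterson olefination: lithiated 21 adds to aldehyde 20 and the bulky silyl groups steer the syn-elimination of silanolate towards the (Z)-enyne.

Step 16
Reactants: 22 (2R,3S,5S,6S)-2-[(2E)-3-bromopent-2-en-1-yl]-3-(tert-butyldimethylsilyloxy)-5-chloro-6-[(2Z)-5-(triisopropylsilyl)pent-2-en-4-yn-1-yl]oxane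
Product: 23 (2R,3S,5S,6S)-2-[(2E)-3-bromopent-2-en-1-yl]-5-chloro-6-[(2Z)-pent-2-en-4-yn-1-yl]oxan-3-ol
Conditions: Bu4NF (TBAF), THF, 0 °C to rt
Reagents that add atoms: none
Why: Fluoride should cleave the alkynyl C–Si bond and the secondary silyl ether in one operation (desilylation driven by the strong Si–F bond).

Step 17
Reactants: 23 (2R,3S,5S,6S)-2-[(2E)-3-bromopent-2-en-1-yl]-5-chloro-6-[(2Z)-pent-2-en-4-yn-1-yl]oxan-3-ol
Product: 24 (2R,3R,5S,6S)-3-bromo-2-[(2E)-3-bromopent-2-en-1-yl]-5-chloro-6-[(2Z)-pent-2-en-4-yn-1-yl]oxane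
Conditions: CBr4, P(n-Oct)3, toluene, 70 °C
Reagents that add atoms: tetrabromomethane, BrC(Br)(Br)Br
Why: Appel-type bromination: the alkoxyphosphonium salt of the equatorial C3 alcohol is displaced by bromide in an SN2 reaction with inversion, which should give the axial bromide cis to the C2 arm and so the all-cis target.

Compound list

1 | methyl 4-nitrobutanoate | COC(=O)CCC[N+](=O)[O-] | starting material
2 | 4-nitrobutanal | O=CCCC[N+](=O)[O-] | intermediate
3 | ethyl (triphenylphosphoranylidene)acetate | CCOC(=O)C=P(c1ccccc1)(c1ccccc1)c1ccccc1 | starting material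
4 | (2S)-4-nitro-2-[(phenylamino)oxy]butanal | O=C[C@@H](ONc1ccccc1)CC[N+](=O)[O-] | intermediate (not isolated)
5 | ethyl (2E,4S)-6-nitro-4-[(phenylamino)oxy]hex-2-enoate | CCOC(=O)/C=C/[C@@H](ONc1ccccc1)CC[N+](=O)[O-] | intermediate
6 | ethyl (2E,4S)-4-hydroxy-6-nitrohex-2-enoate | CCOC(=O)/C=C/[C@@H](O)CC[N+](=O)[O-] | intermediate
7 | ethyl (2E,4S)-4-(tert-butyldimethylsilyloxy)-6-nitrohex-2-enoate | CCOC(=O)/C=C/[C@@H](O[Si](C)(C)C(C)(C)C)CC[N+](=O)[O-] | intermediate
8 | 3-(4-methoxybenzyloxy)propanal | COc1ccc(COCCC=O)cc1 | starting material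
9 | ethyl (2E,4S)-4-(tert-butyldimethylsilyloxy)-7-hydroxy-9-(4-methoxybenzyloxy)-6-nitronon-2-enoate (interconverting C6/C7 isomers) | CCOC(=O)/C=C/[C@@H](O[Si](C)(C)C(C)(C)C)CC(C(O)CCOCc1ccc(OC)cc1)[N+](=O)[O-] | intermediate (not isolated)
10 | ethyl 2-[(2R,3S,5R,6S)-3-(tert-butyldimethylsilyloxy)-6-[2-(4-methoxybenzyloxy)ethyl]-5-nitrooxan-2-yl]acetate (all four ring substituents equatorial) | COc1ccc(COCC[C@@H]2O[C@H](CC(=O)OCC)[C@@H](O[Si](C)(C)C(C)(C)C)C[C@H]2[N+](=O)[O-])cc1 | intermediate
11 | ethyl 2-[(2R,3S,6S)-3-(tert-butyldimethylsilyloxy)-6-[2-(4-methoxybenzyloxy)ethyl]-5-oxooxan-2-yl]acetate | COc1ccc(COCC[C@@H]2O[C@H](CC(=O)OCC)[C@@H](O[Si](C)(C)C(C)(C)C)CC2=O)cc1 | intermediate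
12 | ethyl 2-[(2R,3S,5R,6S)-3-(tert-butyldimethylsilyloxy)-5-hydroxy-6-[2-(4-methoxybenzyloxy)ethyl]oxan-2-yl]acetate (equatorial C5 alcohol) | COc1ccc(COCC[C@@H]2O[C@H](CC(=O)OCC)[C@@H](O[Si](C)(C)C(C)(C)C)C[C@H]2O)cc1 | intermediate
13 | ethyl 2-[(2R,3S,5S,6S)-3-(tert-butyldimethylsilyloxy)-5-chloro-6-[2-(4-methoxybenzyloxy)ethyl]oxan-2-yl]acetate (axial C5 chloride) | COc1ccc(COCC[C@@H]2O[C@H](CC(=O)OCC)[C@@H](O[Si](C)(C)C(C)(C)C)C[C@@H]2Cl)cc1 | intermediate
14 | 2-[(2R,3S,5S,6S)-3-(tert-butyldimethylsilyloxy)-5-chloro-6-[2-(4-methoxybenzyloxy)ethyl]oxan-2-yl]acetaldehyde | COc1ccc(COCC[C@@H]2O[C@H](CC=O)[C@@H](O[Si](C)(C)C(C)(C)C)C[C@@H]2Cl)cc1 | intermediate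
15 | bis(pinacolatoboryl)methane | CC1(C)OB(CB2OC(C)(C)C(C)(C)O2)OC1(C)C | starting material
16 | 1,1-bis(pinacolatoboryl)propane | CCC(B1OC(C)(C)C(C)(C)O1)B1OC(C)(C)C(C)(C)O1 | intermediate
17 | (2R,3S,5S,6S)-3-(tert-butyldimethylsilyloxy)-5-chloro-6-[2-(4-methoxybenzyloxy)ethyl]-2-[(2Z)-3-(pinacolatoboryl)pent-2-en-1-yl]oxane | COc1ccc(COCC[C@@H]2O[C@H](C/C=C(/B3OC(C)(C)C(C)(C)O3)CC)[C@@H](O[Si](C)(C)C(C)(C)C)C[C@@H]2Cl)cc1 | intermediate
18 | (2R,3S,5S,6S)-2-[(2E)-3-bromopent-2-en-1-yl]-3-(tert-butyldimethylsilyloxy)-5-chloro-6-[2-(4-methoxybenzyloxy)ethyl]oxane | COc1ccc(COCC[C@@H]2O[C@H](C/C=C(/Br)CC)[C@@H](O[Si](C)(C)C(C)(C)C)C[C@@H]2Cl)cc1 | intermediate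
19 | (2R,3S,5S,6S)-2-[(2E)-3-bromopent-2-en-1-yl]-3-(tert-butyldimethylsilyloxy)-5-chloro-6-(2-hydroxyethyl)oxane | OCC[C@@H]1O[C@H](C/C=C(/Br)CC)[C@@H](O[Si](C)(C)C(C)(C)C)C[C@@H]1Cl | intermediate
20 | (2R,3S,5S,6S)-2-[(2E)-3-bromopent-2-en-1-yl]-3-(tert-butyldimethylsilyloxy)-5-chloro-6-(2-oxoethyl)oxane | O=CC[C@@H]1O[C@H](C/C=C(/Br)CC)[C@@H](O[Si](C)(C)C(C)(C)C)C[C@@H]1Cl | intermediate
21 | 1,3-bis(triisopropylsilyl)propyne | CC(C)[Si](C(C)C)(C(C)C)CC#C[Si](C(C)C)(C(C)C)C(C)C | starting material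
22 | (2R,3S,5S,6S)-2-[(2E)-3-bromopent-2-en-1-yl]-3-(tert-butyldimethylsilyloxy)-5-chloro-6-[(2Z)-5-(triisopropylsilyl)pent-2-en-4-yn-1-yl]oxane | CC(C)[Si](C#C/C=C\C[C@@H]1O[C@H](C/C=C(/Br)CC)[C@@H](O[Si](C)(C)C(C)(C)C)C[C@@H]1Cl)(C(C)C)C(C)C | intermediate
23 | (2R,3S,5S,6S)-2-[(2E)-3-bromopent-2-en-1-yl]-5-chloro-6-[(2Z)-pent-2-en-4-yn-1-yl]oxan-3-ol (equatorial C3 alcohol) | C#C/C=C\C[C@@H]1O[C@H](C/C=C(/Br)CC)[C@@H](O)C[C@@H]1Cl | intermediate
24 | (2R,3R,5S,6S)-3-bromo-2-[(2E)-3-bromopent-2-en-1-yl]-5-chloro-6-[(2Z)-pent-2-en-4-yn-1-yl]oxane (all four ring substituents cis) | C#C/C=C\C[C@@H]1O[C@H](C/C=C(/Br)CC)[C@H](Br)C[C@@H]1Cl | target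

Total step count: 17. Longest linear sequence: 16 steps (steps 1–9 and 11–17; step 10 prepares reagent 16).

Steps most likely to fail

Step 5. The oxa-Michael closure may be slow, so that retro-nitroaldol cleavage, β-elimination of the released aldehyde and intermolecular conjugate addition of the nitronate take over, or equilibration at C6 may stay incomplete.

Step 11. The two boryl groups may be poorly discriminated in the B–O elimination, which would give mixed or wrong alkene geometry, and the basic carbanion may enolise aldehyde 14 and open the ring by β-elimination. The fallback builds the alkene from an alkyne. It sets out from 14, which a Seyferth–Gilbert homologation (dimethyl (1-diazo-2-oxopropyl)phosphonate, K2CO3, MeOH) should convert into the terminal alkyne F1. Deprotonation and ethylation (n-BuLi, THF, −78 °C, then EtOTf) should give the internal alkyne F2. Hydrozirconation with an excess of Cp2Zr(H)Cl in THF lets zirconium settle on the carbon next to the smaller ethyl group. Bromination with NBS (syn addition of H and Zr, retention in the C–Br bond formation) should then lead to 18, where the route is rejoined and 17 is skipped.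

Step 17. Displacement at C3 must take place on the axial side next to the axial C5 chlorine, so it may be slow and E2 elimination of the alkoxyphosphonium salt may compete. The fallback uses an isolated sulfonate in place of the phosphonium leaving group. It sets out from 23, which is converted into the chloromethanesulfonate F3 (ClCH2SO2Cl, pyridine, CH2Cl2, 0 °C). This compact, strongly activated leaving group is displaced with LiBr in DMF at room temperature with inversion, which should give 24.

Further compounds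

F1 | step 11 | (2R,3S,5S,6S)-3-(tert-butyldimethylsilyloxy)-5-chloro-6-[2-(4-methoxybenzyloxy)ethyl]-2-(prop-2-yn-1-yl)oxane | COc1ccc(COCC[C@@H]2O[C@H](CC#C)[C@@H](O[Si](C)(C)C(C)(C)C)C[C@@H]2Cl)cc1
F2 | step 11 | (2R,3S,5S,6S)-3-(tert-butyldimethylsilyloxy)-5-chloro-6-[2-(4-methoxybenzyloxy)ethyl]-2-(pent-2-yn-1-yl)oxane | COc1ccc(COCC[C@@H]2O[C@H](CC#CCC)[C@@H](O[Si](C)(C)C(C)(C)C)C[C@@H]2Cl)cc1
F3 | step 17 | (2R,3S,5S,6S)-2-[(2E)-3-bromopent-2-en-1-yl]-5-chloro-6-[(2Z)-pent-2-en-4-yn-1-yl]oxan-3-yl chloromethanesulfonate | C#C/C=C\C[C@@H]1O[C@H](C/C=C(/Br)CC)[C@@H](OS(=O)(=O)CCl)C[C@@H]1Cl
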